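## Analysis of the target

Target 26 (CNP0479784.1) is a formyl-phloroglucinol meroterpenoid built on a chroman (O1, C2–C4, C4a–C8a). Its benzene ring is fully substituted: hydroxyls on C5 and C7, formyl groups on C6 and C8, the ether oxygen on C8a and the benzylic C4 on C4a. C2 and C3 are bridged by a seven-carbon chain, so a ten-membered carbocycle is trans-fused to the dihydropyran. That ring holds an exocyclic methylene conjugated with a Z ring alkene and, next to the alkene, a CH carrying a 2-hydroxypropan-2-yl group.

There are four stereocentres: C2 (R, quaternary, oxygen and methyl), C3 (S, ring fusion), C4 (R, 2-methylpropyl) and the carbinol-bearing ring carbon (R). On the pyran the C2 methyl, the C3 ring bond and the C4 isobutyl group lie on one face (H-3 and H-4 cis). The fourth centre is separated from the triad by two methylene groups and needs reagent control.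

The cross-conjugated diene (acid, transannular reactions), the tertiary alcohol, the two o-hydroxyaryl aldehydes and the tert-alkyl aryl ether limit the choice of late reagents and protecting groups. The hard points are the contiguous triad with a quaternary ether carbon beside a hexasubstituted arene, and a ten-membered ring with a Z alkene.

The strategy rests on the arene pattern. C5, C7 and C8a carry oxygen in a 1,3,5 relationship, and C6 and C8 each carry one carbon between two oxygens. C6–C7–C8 with the two pendant carbons is therefore the skeleton of a 3-oxoglutarate, and C5–C4a–C8a is a malonyl unit. The sequence C8a–O1–C2 can then start as the acyl carbon, ring oxygen and alkyl carbon of a δ-lactone.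

## Retrosynthetic reasoning

**26 to 24 (through 25).** The ring alkene is cut. A 1,3-diene with one exocyclic methylene and one ring alkene is the retron of ene–yne metathesis between a terminal alkyne on the chain from C3 and a vinyl group on the carbinol-bearing carbon. The cut is placed last because the diene is the most fragile part of 26; nothing, not even a deprotection, follows it. The forward step has to close a ten-membered ring with a Z alkene.

**24 to 17 (through 23, 22, 21, 20).** These are changes of oxidation level and protection only. The phenols of 24 are unmasked from the methoxymethyl ethers of 23, the terminal alkyne from the silyl alkyne of 22, and the formyl groups from the methyl esters of 20 by reduction to 21 and reoxidation. The arene of 17 thus carries both future formyl carbons as esters on the right ring carbons.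

**20 to 18 (through 19).** The bond between the vinyl group and the remote stereocentre is cut. A secondary carbon with a new C–C bond next to a tertiary alcohol is the retron of anti opening of a trisubstituted epoxide at its less substituted carbon. Epoxide 19 comes from the only electron-rich alkene of 18 by Shi epoxidation. This centre is out of reach of the pyran stereocentres, so a reagent-controlled epoxidation followed by a stereospecific opening is the shortest sure way to set it.

**17 to 14 and 15 (key disconnection).** The arene bonds C5–C6 and C8–C8a are cut, and the aryl ether oxygen is traced back to the ring oxygen of lactone 14. All six arene carbons then come from the malonate-type unit of 14 (C3, lactone carbonyl, exocyclic ester carbon) and from the three central carbons of 15. The gain is that the hexasubstituted arene arrives in one operation with every substituent in place, and that all three pyran stereocentres are fixed in 14 before any arene exists. The forward reaction must achieve two Claisen-type acylations of 15 and keep the lactone oxygen on C2 while it becomes the aryl ether.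

**14 to 10 and 11 (through 13 and 12).** The C4–H bond is cut first: conjugate reduction of 13 sets the benzylic centre relative to C5. The C3=C4 bond of 13 is a Knoevenagel retron within malonate 12, and the ester C–O bond of 12 is an acylation of the tertiary alcohol of 10 by 11. Hydride is added last because addition to C4 anti to the C5 side chain gives the required cis relationship of isobutyl and side chain; adding the isobutyl group last would give the trans isomer.

**10 to 7 (through 9 and 8).** The isobutyl ketone comes from aldehyde 8 and an isobutyl nucleophile, followed by oxidation of 9. Aldehyde 8 comes from selective oxidation of the primary alcohol of 7.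

**7 to 5 and 6; 5 to 4; 6 to 3, 2 and 1.** The bond between C2 of the diol and the butynyl chain is cut. The retron is the copper-mediated anti opening of a 2,3-epoxy alcohol at C2. Epoxide 5 comes from 4 by Sharpless epoxidation, which sets the quaternary carbinol carbon and, after inversion at C2, the future ring-fusion carbon. The chain comes from 1 by way of silyl alkyne 2 and bromide 3.

## Alternatives that were turned down

**Alternative 1:** The ten-membered ring is disconnected by an anionic oxy-Cope retron. A six-membered divinyl carbinol carrying the benzylic side chain would, as its potassium alkoxide, rearrange with four-atom ring expansion to the (2Z,6E)-dienone A1.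
- For: this is a dependable pericyclic way into germacrane-type rings, and it fixes the geometry of both ring alkenes in one step. On macrocycle formation it is stronger than the chosen route, whose metathesis closure is uncertain.
- Against: in A1 the pyran does not exist yet. It would have to be closed by adding the phenol oxygen across the E-trisubstituted alkene of a medium ring that also holds an enone or diene, so the quaternary centre and the ring fusion would depend on ring conformers and on the absence of transannular reactions. Both formyl groups would still have to be introduced on an electron-rich arene late, and two O-methyl groups would have to be cleaved in the presence of the diene and the tertiary alcohol.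
- Comparison: the chosen strategy gives up the pericyclic ring closure. In its place the quaternary ether carbon is set in the first step, the formyl carbons are in place from the arene-forming step, and there are no methyl ethers to remove.

**Alternative 2:** The benzylic carbon and the ring-fusion carbon are joined to their side chains by a Diels–Alder reaction of isoprene A4 across the C3=C4 bond of 5,7-dimethoxycoumarin A3, giving the cis-fused lactone A2. The cyclohexene is then cleaved to release the two chains.
- For: cheap materials, a preformed oxygenated arene, and the correct cis relationship of H-3 and H-4 directly from the cycloaddition. In the first steps it is shorter than the chosen route.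
- Against: an electron-rich coumarin is a poor dienophile, and the orientation of the diene is not secured. A2 is formed without absolute control. The lactone carbonyl of A2 would have to become the quaternary ether carbon by two successive carbon additions and a re-closure, with no element to control that centre. Unmasking the chains, adding the formyl groups and cleaving the methyl ethers make the route long.
- Comparison: the chosen strategy is longer up to the chroman but controls all four stereocentres absolutely.

**Alternative 3:** The ring alkene and the exocyclic methylene are disconnected together: enyne A6 would close by endo ring-closing ene–yne metathesis to A5, the 5,7-di-O-methyl ether of 26.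
- For: the diene and the macrocycle form in one late step from a stable precursor. This is the same closure that the chosen route uses at its end, so on this point the two are equal.
- Against: as a strategy it leaves open how the chroman, its three stereocentres and the hexasubstituted arene of A6 are made. A5 would also still need a double O-demethylation, which the diene and the tertiary alcohol are unlikely to survive.
- Comparison: the chosen strategy supplies the missing arene construction and moves all deprotection ahead of the ring closure.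

Key step: step 11

Remark: 9 is carried as both epimers at its secondary carbinol carbon and 14 as both epimers at C3; each of these carbons later becomes trigonal (ketone carbon of 10, arene carbon C4a of 17).

Remark: from 16 onwards chroman numbering is used; C2, C3 and C4 of the chroman are C6, C5 and C4 of lactone 14.

## Route

Step 1
Reactants: 1 but-3-yn-1-ol
Product: 2 4-[tri(propan-2-yl)silyl]but-3-yn-1-ol
Conditions: n-BuLi (2.1 equiv), THF, −78 °C; i-Pr3SiCl (1.05 equiv), −78 °C to rt; aq. NH4Cl
Reagents that add atoms: chlorotri(propan-2-yl)silane, CC(C)[Si](Cl)(C(C)C)C(C)C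
Why: Double deprotonation gives the alkoxide–acetylide dianion, and the acetylide carbon is silylated by the bulky chlorosilane faster than the aggregated lithium alkoxide oxygen (C-silylation of a terminal alkyne).

Step 2
Reactants: 2 4-[tri(propan-2-yl)silyl]but-3-yn-1-ol
Product: 3 (4-bromobut-1-yn-1-yl)tri(propan-2-yl)silane
Conditions: CBr4, PPh3, CH2Cl2, 0 °C
Reagents that add atoms: tetrabromomethane, BrC(Br)(Br)Br
Why: Appel bromination of a primary alcohol under neutral conditions; the silyl alkyne is inert.

Step 3
Reactants: 4 geraniol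
Product: 5 [(2R,3R)-3-methyl-3-(4-methylpent-3-en-1-yl)oxiran-2-yl]methanol
Conditions: Ti(OiPr)4 (5 mol %), D-(−)-diethyl tartrate (6 mol %), t-BuOOH, 4 Å molecular sieves, CH2Cl2, −20 °C
Reagents that add atoms: tert-butyl hydroperoxide, CC(C)(C)OO
Why: Sharpless asymmetric epoxidation of the allylic alkene only; the D-tartrate ligand directs oxygen to the face that gives the (2R,3R)-epoxide, which fixes the future quaternary ether carbon (C3 of 5) and, through the later inversion, the ring-fusion carbon.

Step 4
Reactants: 3 (4-bromobut-1-yn-1-yl)tri(propan-2-yl)silane; 5 [(2R,3R)-3-methyl-3-(4-methylpent-3-en-1-yl)oxiran-2-yl]methanol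
Product: 7 (2S,3R)-3,7-dimethyl-2-{4-[tri(propan-2-yl)silyl]but-3-yn-1-yl}oct-6-ene-1,3-diol, via Grignard reagent 6 (not isolated)
Conditions: 3 (3.2 equiv), Mg, THF, rt; then CuI (0.3 equiv), 5, THF, −30 to 0 °C; aq. NH4Cl
Reagents that add atoms: none
Why: Copper-catalysed Grignard opening of a 2,3-epoxy alcohol; with a fully substituted C3 the nucleophile attacks C2 and gives the 1,3-diol, anti to the C–O bond, so C2 is inverted while the C3–O bond is untouched.

Step 5
Reactants: 7 (2S,3R)-3,7-dimethyl-2-{4-[tri(propan-2-yl)silyl]but-3-yn-1-yl}oct-6-ene-1,3-diol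
Product: 8 (2R,3R)-3-hydroxy-3,7-dimethyl-2-{4-[tri(propan-2-yl)silyl]but-3-yn-1-yl}oct-6-enal
Conditions: TEMPO (0.1 equiv), PhI(OAc)2 (1.1 equiv), CH2Cl2, rt
Reagents that add atoms: none
Why: Oxoammonium oxidation takes the primary alcohol to the aldehyde and cannot touch the tertiary one; the nearly neutral medium spares the α-stereocentre (the descriptor changes by priority only).

Step 6
Reactants: 8 (2R,3R)-3-hydroxy-3,7-dimethyl-2-{4-[tri(propan-2-yl)silyl]but-3-yn-1-yl}oct-6-enal
Product: 9 (5S,6R)-2,6,10-trimethyl-5-{4-[tri(propan-2-yl)silyl]but-3-yn-1-yl}undec-9-ene-4,6-diol (both C4 epimers)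
Conditions: i-BuMgBr (3 equiv), THF, −78 °C; aq. NH4Cl
Reagents that add atoms: isobutylmagnesium bromide, CC(C)C[Mg]Br
Why: Grignard addition to the aldehyde; the first equivalent forms the magnesium alkoxide, and at −78 °C addition outruns retro-aldol cleavage. The new carbinol centre is removed in step 7.

Step 7
Reactants: 9 (5S,6R)-2,6,10-trimethyl-5-{4-[tri(propan-2-yl)silyl]but-3-yn-1-yl}undec-9-ene-4,6-diol
Product: 10 (5R,6R)-6-hydroxy-2,6,10-trimethyl-5-{4-[tri(propan-2-yl)silyl]but-3-yn-1-yl}undec-9-en-4-one
Conditions: Dess–Martin periodinane (1.3 equiv), NaHCO3, CH2Cl2, 0 °C to rt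
Reagents that add atoms: none
Why: Dess–Martin oxidation of the secondary alcohol; the tertiary alcohol is a spectator, and the buffer guards against epimerisation α to the new ketone and against dehydration.

Step 8
Reactants: 10 (5R,6R)-6-hydroxy-2,6,10-trimethyl-5-{4-[tri(propan-2-yl)silyl]but-3-yn-1-yl}undec-9-en-4-one; 11 methyl 3-chloro-3-oxopropanoate
Product: 12 methyl (5R,6R)-2,6,10-trimethyl-4-oxo-5-{4-[tri(propan-2-yl)silyl]but-3-yn-1-yl}undec-9-en-6-yl propanedioate
Conditions: 11 (3 equiv, slow addition), Et3N (3.5 equiv), CH2Cl2, −20 to 0 °C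
Reagents that add atoms: none
Why: O-Acylation of the hindered tertiary alcohol through the methoxycarbonylketene that Et3N generates from 11; ketenes acylate tertiary alcohols where acid chlorides are slow, and the low temperature holds back β-elimination.

Step 9
Reactants: 12 methyl (5R,6R)-2,6,10-trimethyl-4-oxo-5-{4-[tri(propan-2-yl)silyl]but-3-yn-1-yl}undec-9-en-6-yl propanedioate
Product: 13 methyl (5S,6R)-6-methyl-6-(4-methylpent-3-en-1-yl)-4-(2-methylpropyl)-2-oxo-5-{4-[tri(propan-2-yl)silyl]but-3-yn-1-yl}-5,6-dihydro-2H-pyran-3-carboxylate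
Conditions: TiCl4 (2 equiv), pyridine (4 equiv), THF, 0 °C to rt
Reagents that add atoms: none
Why: Intramolecular Knoevenagel condensation; the titanium enolate of the malonate adds to the ketone in a six-membered closure and titanium-assisted dehydration gives the conjugated alkene. The malonate C–H is far more acidic than the ketone α-H, so ring closure should precede elimination of the acyloxy group or epimerisation.

Step 10
Reactants: 13 methyl (5S,6R)-6-methyl-6-(4-methylpent-3-en-1-yl)-4-(2-methylpropyl)-2-oxo-5-{4-[tri(propan-2-yl)silyl]but-3-yn-1-yl}-5,6-dihydro-2H-pyran-3-carboxylate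
Product: 14 methyl (4R,5S,6R)-6-methyl-6-(4-methylpent-3-en-1-yl)-4-(2-methylpropyl)-2-oxo-5-{4-[tri(propan-2-yl)silyl]but-3-yn-1-yl}oxane-3-carboxylate (both C3 epimers)
Conditions: NaBH4 (1.5 equiv), THF–MeOH (10:1), −40 to 0 °C; then AcOH
Reagents that add atoms: none
Why: Conjugate reduction of the doubly activated alkene. The C5 side chain sits pseudoaxial to avoid allylic strain with the C4 isobutyl group, and hydride should add axially to C4 from the face anti to it, which places isobutyl cis to the C5 chain (4R); the malonate enolate formed protects the lactone from further reduction.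

Step 11
Reactants: 14 methyl (4R,5S,6R)-6-methyl-6-(4-methylpent-3-en-1-yl)-4-(2-methylpropyl)-2-oxo-5-{4-[tri(propan-2-yl)silyl]but-3-yn-1-yl}oxane-3-carboxylate; 15 dimethyl 3-oxopentanedioate
Product: 17 dimethyl (2R,3S,4R)-5,7-dihydroxy-2-methyl-2-(4-methylpent-3-en-1-yl)-4-(2-methylpropyl)-3-{4-[tri(propan-2-yl)silyl]but-3-yn-1-yl}-3,4-dihydro-2H-1-benzopyran-6,8-dicarboxylate, via ring-opened trihydroxy diester 16 (not isolated)
Conditions: 15 (1.5 equiv), NaH (3.5 equiv), DME, 0 to 85 °C; AcOH; then pyridinium p-toluenesulfonate (0.3 equiv), PhMe, 4 Å molecular sieves, 60 °C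
Reagents that add atoms: none
Why: Proposed new method: the sodium enolate of 15 is C-acylated by one carboxyl carbon of the malonate-type unit of 14 (Claisen), and the second methylene of the same oxoglutarate then attacks the other carboxyl carbon in a 6-exo-trig Dieckmann-type closure that completes the carbocycle; because both carbonyls sit on C3 and translactonisation can exchange their roles, the order of the two acylations does not matter. Under base the tetrahedral intermediate at the lactone carbon is expected to expel the tertiary alkoxide, and tautomerisation then gives the aromatic, locally symmetrical trihydroxy diester 16 as its sodium salt. In the acid stage the tertiary hydroxyl adds 6-exo-trig to the ring carbonyl of a keto tautomer of 16 (the two ortho positions are equivalent) and the hemiketal loses water to give the aryl ether, a vinylogous esterification driven by re-aromatisation and by the sieves; any bicyclic hemiketal that survives the base stage enters at the same point. The closest known reactions are the alkoxide-mediated condensation of dialkyl malonates with dialkyl 3-oxoglutarates to 2,4,6-trihydroxybenzene-1,3-dicarboxylates and the acid-catalysed O-alkylation of cyclic 1,3-diones and of phloroglucinol by alcohols; neither has been run with a lactone as the acyl partner or with a tertiary alcohol as the internal nucleophile. No stereocentre is formed: C4 and C5 of 14 are not acidic, and C2 of 17 keeps its configuration as long as the bond from oxygen to that carbon is never broken. The step needs crossed condensation rather than self-condensation, which is addressed by using 15 in excess and only as its preformed enolate (no free ketone). It also needs ring closure through the carbonyl and not through a tertiary cation, which is why the acid is weak and the temperature moderate.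

Step 12
Reactants: 17 dimethyl (2R,3S,4R)-5,7-dihydroxy-2-methyl-2-(4-methylpent-3-en-1-yl)-4-(2-methylpropyl)-3-{4-[tri(propan-2-yl)silyl]but-3-yn-1-yl}-3,4-dihydro-2H-1-benzopyran-6,8-dicarboxylate
Product: 18 dimethyl (2R,3S,4R)-5,7-bis(methoxymethoxy)-2-methyl-2-(4-methylpent-3-en-1-yl)-4-(2-methylpropyl)-3-{4-[tri(propan-2-yl)silyl]but-3-yn-1-yl}-3,4-dihydro-2H-1-benzopyran-6,8-dicarboxylate
Conditions: MeOCH2Cl (3 equiv), i-Pr2NEt (4 equiv), CH2Cl2, 0 °C to reflux
Reagents that add atoms: chloro(methoxy)methane, COCCl
Why: O-Alkylation of both phenols to methoxymethyl ethers; free salicylate-type phenols would be oxidised in step 13 and would divert the hydride reduction of step 15, and these ethers survive every step up to step 18.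

Step 13
Reactants: 18 dimethyl (2R,3S,4R)-5,7-bis(methoxymethoxy)-2-methyl-2-(4-methylpent-3-en-1-yl)-4-(2-methylpropyl)-3-{4-[tri(propan-2-yl)silyl]but-3-yn-1-yl}-3,4-dihydro-2H-1-benzopyran-6,8-dicarboxylate
Product: 19 dimethyl (2R,3S,4R)-2-{2-[(2R)-3,3-dimethyloxiran-2-yl]ethyl}-5,7-bis(methoxymethoxy)-2-methyl-4-(2-methylpropyl)-3-{4-[tri(propan-2-yl)silyl]but-3-yn-1-yl}-3,4-dihydro-2H-1-benzopyran-6,8-dicarboxylate
Conditions: D-fructose-derived Shi ketone (0.3 equiv), KHSO5 (as 2KHSO5·KHSO4·K2SO4), K2CO3, Bu4NHSO4, MeCN–CH2(OMe)2–aq. Na2B4O7 buffer, 0 °C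
Reagents that add atoms: potassium peroxymonosulfate, [K+].[O-]S(=O)(=O)OO
Why: Shi epoxidation of the only electron-rich alkene; the chiral dioxirane from the D-fructose-derived ketone should give the (R)-epoxide through the spiro transition state, by reagent control because the alkene is remote from the other stereocentres.

Step 14
Reactants: 19 dimethyl (2R,3S,4R)-2-{2-[(2R)-3,3-dimethyloxiran-2-yl]ethyl}-5,7-bis(methoxymethoxy)-2-methyl-4-(2-methylpropyl)-3-{4-[tri(propan-2-yl)silyl]but-3-yn-1-yl}-3,4-dihydro-2H-1-benzopyran-6,8-dicarboxylate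
Product: 20 dimethyl (2R,3S,4R)-2-[(3R)-3-ethenyl-4-hydroxy-4-methylpentyl]-5,7-bis(methoxymethoxy)-2-methyl-4-(2-methylpropyl)-3-{4-[tri(propan-2-yl)silyl]but-3-yn-1-yl}-3,4-dihydro-2H-1-benzopyran-6,8-dicarboxylate
Conditions: CH2=CHMgBr (5 equiv), CuI (0.5 equiv), THF, −30 to 0 °C; aq. NH4Cl
Reagents that add atoms: vinylmagnesium bromide, C=C[Mg]Br
Why: Copper-catalysed Grignard opening of the trisubstituted epoxide at its CH carbon with inversion gives the vinyl-bearing (R)-centre and the tertiary alcohol in one step; the two benzoate esters each have two ortho substituents and should resist addition at this temperature.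

Step 15
Reactants: 20 dimethyl (2R,3S,4R)-2-[(3R)-3-ethenyl-4-hydroxy-4-methylpentyl]-5,7-bis(methoxymethoxy)-2-methyl-4-(2-methylpropyl)-3-{4-[tri(propan-2-yl)silyl]but-3-yn-1-yl}-3,4-dihydro-2H-1-benzopyran-6,8-dicarboxylate
Product: 21 (3R)-5-[(2R,3S,4R)-6,8-bis(hydroxymethyl)-5,7-bis(methoxymethoxy)-2-methyl-4-(2-methylpropyl)-3-{4-[tri(propan-2-yl)silyl]but-3-yn-1-yl}-3,4-dihydro-2H-1-benzopyran-2-yl]-3-ethenyl-2-methylpentan-2-ol
Conditions: i-Bu2AlH (7 equiv), CH2Cl2, −78 to −20 °C; aq. potassium sodium tartrate
Reagents that add atoms: none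
Why: Hydride reduction of both hindered aryl esters to benzylic alcohols; the tertiary alcohol is only deprotonated, and at this temperature the silyl alkyne is not hydroaluminated.

Step 16
Reactants: 21 (3R)-5-[(2R,3S,4R)-6,8-bis(hydroxymethyl)-5,7-bis(methoxymethoxy)-2-methyl-4-(2-methylpropyl)-3-{4-[tri(propan-2-yl)silyl]but-3-yn-1-yl}-3,4-dihydro-2H-1-benzopyran-2-yl]-3-ethenyl-2-methylpentan-2-ol
Product: 22 (2R,3S,4R)-2-[(3R)-3-ethenyl-4-hydroxy-4-methylpentyl]-5,7-bis(methoxymethoxy)-2-methyl-4-(2-methylpropyl)-3-{4-[tri(propan-2-yl)silyl]but-3-yn-1-yl}-3,4-dihydro-2H-1-benzopyran-6,8-dicarbaldehyde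
Conditions: MnO2 (20 equiv), CH2Cl2, rt
Reagents that add atoms: none
Why: MnO2 oxidises the two benzylic alcohols to aldehydes and leaves the tertiary alcohol and the alkene alone.

Step 17
Reactants: 22 (2R,3S,4R)-2-[(3R)-3-ethenyl-4-hydroxy-4-methylpentyl]-5,7-bis(methoxymethoxy)-2-methyl-4-(2-methylpropyl)-3-{4-[tri(propan-2-yl)silyl]but-3-yn-1-yl}-3,4-dihydro-2H-1-benzopyran-6,8-dicarbaldehyde
Product: 23 (2R,3S,4R)-3-(but-3-yn-1-yl)-2-[(3R)-3-ethenyl-4-hydroxy-4-methylpentyl]-5,7-bis(methoxymethoxy)-2-methyl-4-(2-methylpropyl)-3,4-dihydro-2H-1-benzopyran-6,8-dicarbaldehyde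
Conditions: Bu4NF (1.5 equiv), THF, 0 °C; aq. NH4Cl
Reagents that add atoms: none
Why: Fluoride cleaves the C(sp)–Si bond; the acetal ethers and the non-enolisable aryl aldehydes are unaffected.

Step 18
Reactants: 23 (2R,3S,4R)-3-(but-3-yn-1-yl)-2-[(3R)-3-ethenyl-4-hydroxy-4-methylpentyl]-5,7-bis(methoxymethoxy)-2-methyl-4-(2-methylpropyl)-3,4-dihydro-2H-1-benzopyran-6,8-dicarbaldehyde
Product: 24 (2R,3S,4R)-3-(but-3-yn-1-yl)-2-[(3R)-3-ethenyl-4-hydroxy-4-methylpentyl]-5,7-dihydroxy-2-methyl-4-(2-methylpropyl)-3,4-dihydro-2H-1-benzopyran-6,8-dicarbaldehyde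
Conditions: 2 M aq. HCl, THF, rt
Reagents that add atoms: none
Why: Acetal hydrolysis; aryl methoxymethyl ethers ortho to formyl groups cleave easily, the tertiary alcohol is not activated towards ionisation, and the acid is used before the diene exists.

Step 19
Reactants: 24 (2R,3S,4R)-3-(but-3-yn-1-yl)-2-[(3R)-3-ethenyl-4-hydroxy-4-methylpentyl]-5,7-dihydroxy-2-methyl-4-(2-methylpropyl)-3,4-dihydro-2H-1-benzopyran-6,8-dicarbaldehyde
Product: 26 target CNP0479784.1, via cross-metathesis triene 25 (not isolated)
Conditions: second-generation Grubbs catalyst (10 mol %), H2C=CH2 (1 atm), PhMe, 50 °C; then argon purge, dilution to 1 mM, second-generation Hoveyda–Grubbs catalyst (10 mol %), 80 °C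
Reagents that add atoms: ethene, C=C
Why: Ene–yne cross-metathesis with ethene turns the terminal alkyne into a 2-substituted buta-1,3-diene, which fixes the exocyclic methylene on the former internal alkyne carbon. After ethene is purged, ring-closing metathesis between the monosubstituted diene terminus and the vinyl group should close the ten-membered ring (the 1,1-disubstituted methylene is unreactive), with the Z alkene expected from the ring size; no stereocentre is formed.

## Compound list

1 | but-3-yn-1-ol | C#CCCO | starting material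
2 | 4-[tri(propan-2-yl)silyl]but-3-yn-1-ol | OCCC#C[Si](C(C)C)(C(C)C)C(C)C | intermediate
3 | (4-bromobut-1-yn-1-yl)tri(propan-2-yl)silane | BrCCC#C[Si](C(C)C)(C(C)C)C(C)C | intermediate
4 | geraniol, (2E)-3,7-dimethylocta-2,6-dien-1-ol | CC(C)=CCC/C(C)=C/CO | starting material
5 | [(2R,3R)-3-methyl-3-(4-methylpent-3-en-1-yl)oxiran-2-yl]methanol | CC(C)=CCC[C@@]1(C)O[C@@H]1CO | intermediate
6 | {4-[tri(propan-2-yl)silyl]but-3-yn-1-yl}magnesium bromide | Br[Mg]CCC#C[Si](C(C)C)(C(C)C)C(C)C | intermediate
7 | (2S,3R)-3,7-dimethyl-2-{4-[tri(propan-2-yl)silyl]but-3-yn-1-yl}oct-6-ene-1,3-diol | CC(C)=CCC[C@@](C)(O)[C@H](CO)CCC#C[Si](C(C)C)(C(C)C)C(C)C | intermediate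
8 | (2R,3R)-3-hydroxy-3,7-dimethyl-2-{4-[tri(propan-2-yl)silyl]but-3-yn-1-yl}oct-6-enal | CC(C)=CCC[C@@](C)(O)[C@H](C=O)CCC#C[Si](C(C)C)(C(C)C)C(C)C | intermediate
9 | (5S,6R)-2,6,10-trimethyl-5-{4-[tri(propan-2-yl)silyl]but-3-yn-1-yl}undec-9-ene-4,6-diol (both C4 epimers) | CC(C)=CCC[C@@](C)(O)[C@H](C(O)CC(C)C)CCC#C[Si](C(C)C)(C(C)C)C(C)C | intermediate
10 | (5R,6R)-6-hydroxy-2,6,10-trimethyl-5-{4-[tri(propan-2-yl)silyl]but-3-yn-1-yl}undec-9-en-4-one | CC(C)=CCC[C@@](C)(O)[C@H](C(=O)CC(C)C)CCC#C[Si](C(C)C)(C(C)C)C(C)C | intermediate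
11 | methyl 3-chloro-3-oxopropanoate | COC(=O)CC(Cl)=O | starting material
12 | methyl (5R,6R)-2,6,10-trimethyl-4-oxo-5-{4-[tri(propan-2-yl)silyl]but-3-yn-1-yl}undec-9-en-6-yl propanedioate | CC(C)=CCC[C@@](C)(OC(=O)CC(=O)OC)[C@H](C(=O)CC(C)C)CCC#C[Si](C(C)C)(C(C)C)C(C)C | intermediate
13 | methyl (5S,6R)-6-methyl-6-(4-methylpent-3-en-1-yl)-4-(2-methylpropyl)-2-oxo-5-{4-[tri(propan-2-yl)silyl]but-3-yn-1-yl}-5,6-dihydro-2H-pyran-3-carboxylate | CC(C)=CCC[C@@]1(C)OC(=O)C(C(=O)OC)=C(CC(C)C)[C@@H]1CCC#C[Si](C(C)C)(C(C)C)C(C)C | intermediate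
14 | methyl (4R,5S,6R)-6-methyl-6-(4-methylpent-3-en-1-yl)-4-(2-methylpropyl)-2-oxo-5-{4-[tri(propan-2-yl)silyl]but-3-yn-1-yl}oxane-3-carboxylate (both C3 epimers) | CC(C)=CCC[C@@]1(C)OC(=O)C(C(=O)OC)[C@H](CC(C)C)[C@@H]1CCC#C[Si](C(C)C)(C(C)C)C(C)C | intermediate
15 | dimethyl 3-oxopentanedioate | COC(=O)CC(=O)CC(=O)OC | starting material
16 | dimethyl 2,4,6-trihydroxy-5-[(4R,5S,6R)-6-hydroxy-2,6,10-trimethyl-5-{4-[tri(propan-2-yl)silyl]but-3-yn-1-yl}undec-9-en-4-yl]benzene-1,3-dicarboxylate | CC(C)=CCC[C@@](C)(O)[C@@H](CCC#C[Si](C(C)C)(C(C)C)C(C)C)[C@@H](CC(C)C)c1c(O)c(C(=O)OC)c(O)c(C(=O)OC)c1O | intermediate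
17 | dimethyl (2R,3S,4R)-5,7-dihydroxy-2-methyl-2-(4-methylpent-3-en-1-yl)-4-(2-methylpropyl)-3-{4-[tri(propan-2-yl)silyl]but-3-yn-1-yl}-3,4-dihydro-2H-1-benzopyran-6,8-dicarboxylate | CC(C)=CCC[C@@]2(C)Oc3c(C(=O)OC)c(O)c(C(=O)OC)c(O)c3[C@H](CC(C)C)[C@@H]2CCC#C[Si](C(C)C)(C(C)C)C(C)C | intermediate
18 | dimethyl (2R,3S,4R)-5,7-bis(methoxymethoxy)-2-methyl-2-(4-methylpent-3-en-1-yl)-4-(2-methylpropyl)-3-{4-[tri(propan-2-yl)silyl]but-3-yn-1-yl}-3,4-dihydro-2H-1-benzopyran-6,8-dicarboxylate | CC(C)=CCC[C@@]2(C)Oc3c(C(=O)OC)c(OCOC)c(C(=O)OC)c(OCOC)c3[C@H](CC(C)C)[C@@H]2CCC#C[Si](C(C)C)(C(C)C)C(C)C | intermediate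
19 | dimethyl (2R,3S,4R)-2-{2-[(2R)-3,3-dimethyloxiran-2-yl]ethyl}-5,7-bis(methoxymethoxy)-2-methyl-4-(2-methylpropyl)-3-{4-[tri(propan-2-yl)silyl]but-3-yn-1-yl}-3,4-dihydro-2H-1-benzopyran-6,8-dicarboxylate | CC1(C)O[C@@H]1CC[C@@]2(C)Oc3c(C(=O)OC)c(OCOC)c(C(=O)OC)c(OCOC)c3[C@H](CC(C)C)[C@@H]2CCC#C[Si](C(C)C)(C(C)C)C(C)C | intermediate
20 | dimethyl (2R,3S,4R)-2-[(3R)-3-ethenyl-4-hydroxy-4-methylpentyl]-5,7-bis(methoxymethoxy)-2-methyl-4-(2-methylpropyl)-3-{4-[tri(propan-2-yl)silyl]but-3-yn-1-yl}-3,4-dihydro-2H-1-benzopyran-6,8-dicarboxylate | C=C[C@H](C(C)(C)O)CC[C@@]2(C)Oc3c(C(=O)OC)c(OCOC)c(C(=O)OC)c(OCOC)c3[C@H](CC(C)C)[C@@H]2CCC#C[Si](C(C)C)(C(C)C)C(C)C | intermediate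
21 | (3R)-5-[(2R,3S,4R)-6,8-bis(hydroxymethyl)-5,7-bis(methoxymethoxy)-2-methyl-4-(2-methylpropyl)-3-{4-[tri(propan-2-yl)silyl]but-3-yn-1-yl}-3,4-dihydro-2H-1-benzopyran-2-yl]-3-ethenyl-2-methylpentan-2-ol | C=C[C@H](C(C)(C)O)CC[C@@]2(C)Oc3c(CO)c(OCOC)c(CO)c(OCOC)c3[C@H](CC(C)C)[C@@H]2CCC#C[Si](C(C)C)(C(C)C)C(C)C | intermediate
22 | (2R,3S,4R)-2-[(3R)-3-ethenyl-4-hydroxy-4-methylpentyl]-5,7-bis(methoxymethoxy)-2-methyl-4-(2-methylpropyl)-3-{4-[tri(propan-2-yl)silyl]but-3-yn-1-yl}-3,4-dihydro-2H-1-benzopyran-6,8-dicarbaldehyde | C=C[C@H](C(C)(C)O)CC[C@@]2(C)Oc3c(C=O)c(OCOC)c(C=O)c(OCOC)c3[C@H](CC(C)C)[C@@H]2CCC#C[Si](C(C)C)(C(C)C)C(C)C | intermediate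
23 | (2R,3S,4R)-3-(but-3-yn-1-yl)-2-[(3R)-3-ethenyl-4-hydroxy-4-methylpentyl]-5,7-bis(methoxymethoxy)-2-methyl-4-(2-methylpropyl)-3,4-dihydro-2H-1-benzopyran-6,8-dicarbaldehyde | C=C[C@H](C(C)(C)O)CC[C@@]2(C)Oc3c(C=O)c(OCOC)c(C=O)c(OCOC)c3[C@H](CC(C)C)[C@@H]2CCC#C | intermediate
24 | (2R,3S,4R)-3-(but-3-yn-1-yl)-2-[(3R)-3-ethenyl-4-hydroxy-4-methylpentyl]-5,7-dihydroxy-2-methyl-4-(2-methylpropyl)-3,4-dihydro-2H-1-benzopyran-6,8-dicarbaldehyde | C=C[C@H](C(C)(C)O)CC[C@@]2(C)Oc3c(C=O)c(O)c(C=O)c(O)c3[C@H](CC(C)C)[C@@H]2CCC#C | intermediate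
25 | (2R,3S,4R)-2-[(3R)-3-ethenyl-4-hydroxy-4-methylpentyl]-5,7-dihydroxy-2-methyl-3-(3-methylidenepent-4-en-1-yl)-4-(2-methylpropyl)-3,4-dihydro-2H-1-benzopyran-6,8-dicarbaldehyde | C=C[C@H](C(C)(C)O)CC[C@@]2(C)Oc3c(C=O)c(O)c(C=O)c(O)c3[C@H](CC(C)C)[C@@H]2CCC(=C)C=C | intermediate
26 | CNP0479784.1: 5,7-dihydroxy-6,8-diformylchroman (2R,3S,4R) with 2-methyl and 4-(2-methylpropyl), whose C2 and C3 are bridged by a seven-carbon chain carrying an exocyclic methylene, a Z ring alkene and an (R)-CH bearing 2-hydroxypropan-2-yl | C=C1/C=C\[C@H](C(C)(C)O)CC[C@@]2(C)Oc3c(C=O)c(O)c(C=O)c(O)c3[C@H](CC(C)C)[C@@H]2CC1 | target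

## Step count and least certain steps

Total: 19 steps. Longest linear sequence: 18 steps (steps 1, 2 and 4–19, from but-3-yn-1-ol); from geraniol it is 17 steps (steps 3–19).

**Step 11 (key step, proposed new method).**
- Most likely failures in the base stage: the crossed acylation loses to self-condensation of 15, or 14 is simply deprotonated at its malonate-type C3–H and rests as an unreactive enolate.
- Most likely failure in the acid stage: ionisation of the tertiary alcohol competes with addition to the keto tautomer, which would erode the configuration at C2 or lead to elimination.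
- Fallback (known reaction types): it sets out from 14 and returns at 17. Thionation of the lactone carbonyl of 14 with Lawesson's reagent (PhMe, 90 °C) would give the thionolactone F1. S-Methylation of its enolate (NaH, MeI, THF) would give the cyclic ketene O,S-acetal F2. Treatment of F2 with the sodium enolate of 15 (NaH, DMF, 60–80 °C) should proceed by addition–elimination at C2 with loss of methanethiolate, then Dieckmann closure onto the C3 ester and enolisation to 17. This is the arene annulation known for α-oxo ketene S,S- and O,S-acetals with 1,3-dicarbonyl carbanions. Methanethiolate is a far better leaving group than the tertiary alkoxide, so the ring oxygen stays on C2 and no acid stage is needed.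

**Step 19.**
- Most likely failures: intermolecular metathesis (dimers and oligomers) outcompetes closure of the strained ten-membered ring; the ring alkene forms with poor geometric control; the catalyst is lost to the acidic, chelating o-formyl phenols.
- Fallback: it sets out from 23 and returns at 26. Ring closure is moved ahead of phenol deprotection and the diene is isolated. Cross-metathesis of 23 with ethene (second-generation Grubbs catalyst, 1 atm, PhMe, 50 °C) would give the protected triene F3. Slow addition of F3 to second-generation Hoveyda–Grubbs catalyst at 1 mM (PhMe, 80 °C) would close the ring on the neutral substrate to the protected macrocycle F4. The two activated aryl acetals would then be removed without protic acid by chelation-assisted cleavage (MgBr2·OEt2, EtSH, Et2O, 0 °C) to give 26.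

**Step 10.**
- Most likely failure: poor facial selectivity of hydride delivery to C4, because the pseudoaxial 4-methylpent-3-enyl group on C6 lies on the same face that the C5 chain leaves open.
- Fallback: it sets out from 13 and returns at 14. Substrate control is replaced by reagent control, using copper hydride catalysis with a chiral bisphosphine (Cu(OAc)2, (R)- or (S)-DTBM-SEGPHOS, (EtO)2MeSiH, t-BuOH, PhMe), with the ligand enantiomer chosen for the required face. This fallback makes no compound outside the list (F0).

**Step 14.**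
- Most likely failure: SN2 attack at an epoxide carbon flanked by a fully substituted carbon is slow, so that rearrangement of the epoxide to a ketone or attack of the Grignard reagent on the esters takes over.
- Fallback: it sets out from 19 and returns at 20. Opening of 19 with lithium acetylide (LiC≡CH·H2NCH2CH2NH2, DMSO, rt), a small uncomplexed nucleophile, at the same carbon with inversion would give the ethynyl carbinol F5. Semihydrogenation of its terminal alkyne (H2, Pd/CaCO3 poisoned with Pb(OAc)2, quinoline, EtOAc), which should be much faster than reduction of the silyl-capped internal alkyne, would give 20.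

## Further compounds

F1 | step 11 | methyl (4R,5S,6R)-6-methyl-6-(4-methylpent-3-en-1-yl)-4-(2-methylpropyl)-2-sulfanylidene-5-{4-[tri(propan-2-yl)silyl]but-3-yn-1-yl}oxane-3-carboxylate (both C3 epimers) | CC(C)=CCC[C@@]1(C)OC(=S)C(C(=O)OC)[C@H](CC(C)C)[C@@H]1CCC#C[Si](C(C)C)(C(C)C)C(C)C
F2 | step 11 | methyl (4R,5S,6R)-6-methyl-6-(4-methylpent-3-en-1-yl)-4-(2-methylpropyl)-2-(methylsulfanyl)-5-{4-[tri(propan-2-yl)silyl]but-3-yn-1-yl}-5,6-dihydro-4H-pyran-3-carboxylate | CC(C)=CCC[C@@]1(C)OC(SC)=C(C(=O)OC)[C@H](CC(C)C)[C@@H]1CCC#C[Si](C(C)C)(C(C)C)C(C)C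
F3 | step 19 | (2R,3S,4R)-2-[(3R)-3-ethenyl-4-hydroxy-4-methylpentyl]-5,7-bis(methoxymethoxy)-2-methyl-3-(3-methylidenepent-4-en-1-yl)-4-(2-methylpropyl)-3,4-dihydro-2H-1-benzopyran-6,8-dicarbaldehyde | C=C[C@H](C(C)(C)O)CC[C@@]2(C)Oc3c(C=O)c(OCOC)c(C=O)c(OCOC)c3[C@H](CC(C)C)[C@@H]2CCC(=C)C=C
F4 | step 19 | 5,7-bis(methoxymethyl) ether of 26 | C=C1/C=C\[C@H](C(C)(C)O)CC[C@@]2(C)Oc3c(C=O)c(OCOC)c(C=O)c(OCOC)c3[C@H](CC(C)C)[C@@H]2CC1
F0 | step 10 | none | none
F5 | step 14 | dimethyl (2R,3S,4R)-2-[(3R)-3-ethynyl-4-hydroxy-4-methylpentyl]-5,7-bis(methoxymethoxy)-2-methyl-4-(2-methylpropyl)-3-{4-[tri(propan-2-yl)silyl]but-3-yn-1-yl}-3,4-dihydro-2H-1-benzopyran-6,8-dicarboxylate | C#C[C@H](C(C)(C)O)CC[C@@]2(C)Oc3c(C(=O)OC)c(OCOC)c(C(=O)OC)c(OCOC)c3[C@H](CC(C)C)[C@@H]2CCC#C[Si](C(C)C)(C(C)C)C(C)C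
A1 | alternative 1 | ten-membered (2Z,6E)-dienone carrying the benzylic side chain | O=C1/C=C\[C@H](C(C)(C)O[Si](CC)(CC)CC)C/C=C(C)/[C@@H](CC1)[C@@H](CC(C)C)c1c(OC)cc(OC)cc1OCOC
A2 | alternative 2 | cis-1,3-dimethoxy-9-methyl-6a,7,10,10a-tetrahydro-6H-benzo[c]chromen-6-one | O=C1Oc2cc(OC)cc(OC)c2[C@@H]2CC(C)=CC[C@H]12
A3 | alternative 2 | 5,7-dimethoxycoumarin (5,7-dimethoxy-2H-1-benzopyran-2-one) | COc1cc(OC)c2ccc(=O)oc2c1
A4 | alternative 2 | isoprene (2-methylbuta-1,3-diene) | C=CC(C)=C
A5 | alternative 3 | 5,7-di-O-methyl ether of 26 | C=C1/C=C\[C@H](C(C)(C)O)CC[C@@]2(C)Oc3c(C=O)c(OC)c(C=O)c(OC)c3[C@H](CC(C)C)[C@@H]2CC1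
A6 | alternative 3 | (2R,3S,4R)-3-(but-3-yn-1-yl)-2-[(3R)-3-ethenyl-4-hydroxy-4-methylpentyl]-5,7-dimethoxy-2-methyl-4-(2-methylpropyl)-3,4-dihydro-2H-1-benzopyran-6,8-dicarbaldehyde | C=C[C@H](C(C)(C)O)CC[C@@]2(C)Oc3c(C=O)c(OC)c(C=O)c(OC)c3[C@H](CC(C)C)[C@@H]2CCC#C
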